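At early times the solid J of this flask goes two ways at once: it pairs to J2 or it dissolves to E.

    J ⇌ E, rate k1*(cs1 - [E]) while solid is left; crystals form when [E] > cs1 (cs1 = 0.39 M, k1 = 0.039 /s)
    E + Q → E.Q (k2 = 0.087 /M/s)
    2 E → E2 (k3 = 0.10 /M/s)
    G ⇌ E.Q, rate k4*(cs4 - [E.Q]) while solid is left; crystals form when [E.Q] > cs4 (cs4 = 0.13 M, k4 = 0.42 /s)
    2 J → J2 (k5 = 0.10 /M/s)

J 0.57 M; Q 0.950 equiv; time 1.0 min

- Wednesday's: doubling the dissolution coefficient of step 1, all else as stated
- Thursday's: doubling the amount of Q, all else as stated
- Monday's: doubling the dissolution coefficient of step 4, all else as stated
- Sunday's: doubling the solubility in step 1, all else as stated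

- percentages count the J that a species holds: one E2 or J2 counts as two
- E.Q is meant together with its G
- a step written with two of one species runs at k times the square of its concentration and takes two of it each time
- solid, in amounts per volume of the solution: J, G
- at the start none of J is in solution
- run time (flask): 1.0 min

1. E.Q and G together at 1.0 min, in percent of the J charged
2. the change that raises the amount of E.Q and G together at 1.0 min, in percent of the J charged most ("none" if none brings more than 2 percentage points) (Wednesday's / Thursday's / Monday's / Sunday's / none)
3. amount of E.Q and G together at 1.0 min, in percent of the J charged, after Thursday's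

At the start, pairing takes solid J at 0.0650 M/s, faster than dissolving at 0.0152 M/s. But pairing falls with the square of cJ, so with dissolving held at that starting rate the two rates cross at cJ = 0.276 M. I count the J above that as lost and the J below it as dissolved, which sends 48.4 % of the charge across.

Dissolved E forks too. With cQ at its charge, 0.541 M, Q and pairing take E equally fast at cE = 0.236 M. This is the crossover concentration of E; cE against it gives the selectivity of the fork. Setting dissolving equal to both uses gives cE = 0.135 M, below the crossover. So Q gets a share 63.6 % of the E. E's half-life against Q, 0.245 min, is shorter than the run, so I count the E as passed on, and I commit to 30.8 % of the J charged in E.Q and G.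

Thursday's doubles the crossover and gives 40.0 %. The same sum gives 38.1 % for Wednesday's and 34.6 % for Sunday's, both less.

The forecast gave 31 % (26 % to 36 %), 42 % after Thursday's (36 % to 48 %) and Sunday's as best, holding that “doubling the solubility gets the most E across in that window”.

The flask gives 31.2 %, and 43.0 % after Thursday's. The best change is Thursday's, with 12 percentage points against 4.6 points for Sunday's, 4 points for Wednesday's and 0 points for Monday's.

My weak link is the steady cE. At 0.189 min the reading has Q taking E 2.2 times as fast as pairing does, which, with cQ taken at its charge, puts cE near 0.109 M, less than my 0.135 M. Q's share at that moment is then 68.8 %. In the neighbour with 0.380 equiv of Q, the crossover falls to 0.0942 M, and the same balance puts cE at 0.167 M, above it, so I expect 17.5 %. That neighbour holds 15.7 % in E.Q and G, and 24.9 % in E2.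

(The rate constants are invented; no experiment stands behind them.)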